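**Plan**

- Retrosynthesis: the methyl and hydroxyl pattern of the target is taken back to a 5,8-dihydroxy-6,7-dimethoxyflavone, whose ring A is then cut at C8–C8a and at C5–C4a.
- Enabling feature: C5, C6, C7 and C8 of ring A are contiguous and all carry oxygen, so they map onto the four carbons of dimethyl squarate; C4a and C8a are C3 and the neighbouring C2–H carbon of a 4-pyranone that already holds ring B.
- Forward order: ring B aldehyde, then ring C (hetero-Diels–Alder, α-iodination, dehydrogenation), then the C5–C4a bond (pyranonyl Grignard plus squarate), then ring A by thermal cyclobutenone ring expansion (C8–C8a bond).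
- Endgame: methylate O8, free O6 by chelation-directed demethylation, benzylate O6 and O2', methylate O5, hydrogenolyse.
- Stereochemistry: the target has no stereocentre; the centres met on the way are racemic and are erased by aromatisation.

Key step: step 6

Assumption: the AlCl3 conditions of step 8 are taken to cleave the 2'-benzyl ether completely along with the 6-methyl ether, so O2' is benzylated again together with O6 in step 9.

**Route**

Step 1
Reactants: 1 2-hydroxy-6-methoxybenzaldehyde
Product: 2 2-(benzyloxy)-6-methoxybenzaldehyde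
Conditions: BnBr, K2CO3, DMF, rt
Reagents that add atoms: benzyl bromide, BrCc1ccccc1
Why: Williamson etherification of the phenol, which leaves the aldehyde untouched under carbonate conditions.

Step 2
Reactants: 2 2-(benzyloxy)-6-methoxybenzaldehyde; 3 (E)-1-methoxy-3-(trimethylsilyloxy)buta-1,3-diene (Danishefsky's diene)
Product: 5 2-[2-(benzyloxy)-6-methoxyphenyl]-2,3-dihydro-4H-pyran-4-one (racemic), via silyl enol ether cycloadduct 4 (not isolated)
Conditions: ZnCl2 (1 equiv), THF, rt; then TFA (cat.), CH2Cl2, rt; aq. NaHCO3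
Reagents that add atoms: none
Why: the ZnCl2-mediated hetero-Diels–Alder reaction of an aromatic aldehyde with Danishefsky's diene, followed by acid-induced loss of methanol and of the silyl group, is the standard entry to 2-aryl-2,3-dihydro-4H-pyran-4-ones, and the new C2 centre, formed racemic, is erased in step 4.

Step 3
Reactants: 5 2-[2-(benzyloxy)-6-methoxyphenyl]-2,3-dihydro-4H-pyran-4-one
Product: 6 2-[2-(benzyloxy)-6-methoxyphenyl]-5-iodo-2,3-dihydro-4H-pyran-4-one (racemic)
Conditions: I2, pyridine, CH2Cl2, 0 °C to rt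
Reagents that add atoms: iodine, II
Why: Johnson-type α-iodination of the vinylogous ester can occur only at C5, the single enone α-carbon, and I2 in pyridine is too weak an electrophile to iodinate the dialkoxyarene of ring B.

Step 4
Reactants: 6 2-[2-(benzyloxy)-6-methoxyphenyl]-5-iodo-2,3-dihydro-4H-pyran-4-one
Product: 7 2-[2-(benzyloxy)-6-methoxyphenyl]-5-iodo-4H-pyran-4-one
Conditions: DDQ, 1,4-dioxane, 100 °C
Reagents that add atoms: none
Why: DDQ dehydrogenation across C2–C3, as in the flavanone-to-flavone oxidation, is driven by loss of the benzylic, oxygen-stabilised C2 hydride and by formation of the 4-pyranone, while the vinyl iodide and the benzyl aryl ether are inert to DDQ.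

Step 5
Reactants: 7 2-[2-(benzyloxy)-6-methoxyphenyl]-5-iodo-4H-pyran-4-one; 8 dimethyl squarate
Product: 10 4-{6-[2-(benzyloxy)-6-methoxyphenyl]-4-oxo-4H-pyran-3-yl}-4-hydroxy-2,3-dimethoxycyclobut-2-en-1-one (racemic), via pyranonylmagnesium chloride 9 (not isolated)
Conditions: i-PrMgCl·LiCl, THF, −40 °C; cannulated into 8 (1.5 equiv), THF, −78 °C; sat. aq. NH4Cl
Reagents that add atoms: none
Why: iodine–magnesium exchange on an α-iodo 4-pyranone (as practised on 3-iodochromones) gives a carbonyl-chelated alkenyl Grignard reagent that has no enolisable hydrogen and should not ring-open at low temperature, and its inverse addition to excess squarate is the usual 1,2-mono-addition of organometallics to a squarate carbonyl, the new carbinol centre being racemic and lost in step 6.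

Step 6
Reactants: 10 4-{6-[2-(benzyloxy)-6-methoxyphenyl]-4-oxo-4H-pyran-3-yl}-4-hydroxy-2,3-dimethoxycyclobut-2-en-1-one
Product: 13 2'-(benzyloxy)-5,8-dihydroxy-6,7,6'-trimethoxyflavone, via Z-dienylketene 11 (not isolated), via cyclohexadienone 12 (not isolated)
Conditions: degassed toluene (0.02 M), 110 °C, argon
Reagents that add atoms: none
Why: Heating should cleave the C1–C4 bond of the cyclobutenone in a conrotatory 4π electrocyclic opening, the hydroxyl turning outward so that the pyranonyl group lies cis to the ketene in 11. A thermal 6π electrocyclisation then joins the ketene carbon to the pyranone C2–H carbon, which forms the C8–C8a bond and closes ring A as the six-membered carbocycle of 12, and enolisation of the C8a–H ketone gives the aromatic 5,8-hydroquinone 13. The closest known reaction type is the Moore rearrangement of 4-alkenyl- and 4-(hetero)aryl-4-hydroxycyclobutenones to hydroquinones, with the pyranone C2=C3 bond playing the part of the alkenyl unit. No stereocentre is created for good, since the carbinol centre of 10 and the transient C8a centre of 12 both vanish on aromatisation. The step needs torquoselectivity, secured by the preference of the donor hydroxyl for outward rotation, and regioselective closure, secured because the attachment carbon has only one neighbouring sp2 C–H (the other neighbour is the C4 carbonyl carbon). Exclusion of air keeps the product at the hydroquinone level instead of the 5,8-quinone.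

Step 7
Reactants: 13 2'-(benzyloxy)-5,8-dihydroxy-6,7,6'-trimethoxyflavone
Product: 14 2'-(benzyloxy)-5-hydroxy-6,7,8,6'-tetramethoxyflavone
Conditions: MeI (1.1 equiv), K2CO3, degassed acetone, rt, argon
Reagents that add atoms: iodomethane, CI
Why: in this Williamson methylation the 5-hydroxyl is hydrogen-bonded to the C4 carbonyl and far less nucleophilic, so one equivalent of iodomethane should alkylate only O8.

Step 8
Reactants: 14 2'-(benzyloxy)-5-hydroxy-6,7,8,6'-tetramethoxyflavone
Product: 15 5,6,2'-trihydroxy-7,8,6'-trimethoxyflavone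
Conditions: AlCl3 (excess), MeCN, 70 °C; then 2 M HCl
Reagents that add atoms: none
Why: in this chelation-directed Lewis-acid ether cleavage the aluminium held by the 5-oxygen and the C4 carbonyl reaches only the neighbouring 6-methoxyl, whose methyl is removed by chloride while the 7-, 8- and 6'-methyl ethers have no such chelate, and the benzyl aryl ether is expected to fall under the same conditions.

Step 9
Reactants: 15 5,6,2'-trihydroxy-7,8,6'-trimethoxyflavone
Product: 16 6,2'-bis(benzyloxy)-5-hydroxy-7,8,6'-trimethoxyflavone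
Conditions: BnBr (2.2 equiv), K2CO3, degassed DMF, rt, argon
Reagents that add atoms: benzyl bromide, BrCc1ccccc1
Why: Williamson benzylation takes the two free phenols at O6 and O2' and again spares the chelated 5-hydroxyl, which is the usual order of reactivity in 5-hydroxyflavones.

Step 10
Reactants: 16 6,2'-bis(benzyloxy)-5-hydroxy-7,8,6'-trimethoxyflavone
Product: 17 6,2'-bis(benzyloxy)-5,7,8,6'-tetramethoxyflavone
Conditions: MeI (excess), K2CO3, DMF, 50 °C
Reagents that add atoms: iodomethane, CI
Why: with every other phenol capped, forcing Williamson conditions methylate the remaining chelated 5-hydroxyl, as is routine for 5-hydroxyflavones.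

Step 11
Reactants: 17 6,2'-bis(benzyloxy)-5,7,8,6'-tetramethoxyflavone
Product: 18 6,2'-dihydroxy-5,7,8,6'-tetramethoxyflavone
Conditions: H2 (1 atm), Pd/C (10% palladium on carbon), EtOAc–MeOH, rt
Reagents that add atoms: none
Why: catalytic hydrogenolysis cleaves both benzyl aryl ethers under conditions that do not reduce the C2=C3 bond of the pyranone ring or touch the methyl ethers.

**Compound list**

1 | 2-hydroxy-6-methoxybenzaldehyde | COc1cccc(O)c1C=O | starting material
2 | 2-(benzyloxy)-6-methoxybenzaldehyde | COc1cccc(OCc2ccccc2)c1C=O | intermediate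
3 | (E)-1-methoxy-3-(trimethylsilyloxy)buta-1,3-diene | CO/C=C/C(=C)O[Si](C)(C)C | starting material
4 | 2-[2-(benzyloxy)-6-methoxyphenyl]-6-methoxy-4-(trimethylsilyloxy)-3,6-dihydro-2H-pyran (racemic, both C6 epimers, not isolated) | COC1C=C(O[Si](C)(C)C)CC(c2c(OC)cccc2OCc2ccccc2)O1 | intermediate
5 | 2-[2-(benzyloxy)-6-methoxyphenyl]-2,3-dihydro-4H-pyran-4-one (racemic) | O=C1C=COC(c2c(OC)cccc2OCc2ccccc2)C1 | intermediate
6 | 2-[2-(benzyloxy)-6-methoxyphenyl]-5-iodo-2,3-dihydro-4H-pyran-4-one (racemic) | O=C1CC(c2c(OC)cccc2OCc2ccccc2)OC=C1I | intermediate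
7 | 2-[2-(benzyloxy)-6-methoxyphenyl]-5-iodo-4H-pyran-4-one | COc1cccc(OCc2ccccc2)c1-c1cc(=O)c(I)co1 | intermediate
8 | dimethyl squarate (3,4-dimethoxycyclobut-3-ene-1,2-dione) | COC1=C(OC)C(=O)C1=O | starting material
9 | {6-[2-(benzyloxy)-6-methoxyphenyl]-4-oxo-4H-pyran-3-yl}magnesium chloride, LiCl complex (not isolated) | COc1cccc(OCc2ccccc2)c1-c1cc(=O)c([Mg]Cl)co1.[Li+].[Cl-] | intermediate
10 | 4-{6-[2-(benzyloxy)-6-methoxyphenyl]-4-oxo-4H-pyran-3-yl}-4-hydroxy-2,3-dimethoxycyclobut-2-en-1-one (racemic) | COC1=C(OC)C(O)(c2coc(-c3c(OC)cccc3OCc3ccccc3)cc2=O)C1=O | intermediate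
11 | (Z)-4-{6-[2-(benzyloxy)-6-methoxyphenyl]-4-oxo-4H-pyran-3-yl}-4-hydroxy-2,3-dimethoxybuta-1,3-dien-1-one (dienylketene, pyranonyl cis to the ketene-bearing carbon, not isolated) | COC(=C=O)/C(OC)=C(/O)c1coc(-c2c(OC)cccc2OCc2ccccc2)cc1=O | intermediate
12 | 2-[2-(benzyloxy)-6-methoxyphenyl]-5-hydroxy-6,7-dimethoxy-8aH-chromene-4,8-dione (racemic, 8a-H keto tautomer of 13, not isolated) | COC1=C(OC)C(=O)C2OC(-c3c(OC)cccc3OCc3ccccc3)=CC(=O)C2=C1O | intermediate
13 | 2'-(benzyloxy)-5,8-dihydroxy-6,7,6'-trimethoxyflavone | COc1cccc(OCc2ccccc2)c1-c1cc(=O)c2c(O)c(OC)c(OC)c(O)c2o1 | intermediate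
14 | 2'-(benzyloxy)-5-hydroxy-6,7,8,6'-tetramethoxyflavone | COc1cccc(OCc2ccccc2)c1-c1cc(=O)c2c(O)c(OC)c(OC)c(OC)c2o1 | intermediate
15 | 5,6,2'-trihydroxy-7,8,6'-trimethoxyflavone | COc1cccc(O)c1-c1cc(=O)c2c(O)c(O)c(OC)c(OC)c2o1 | intermediate
16 | 6,2'-bis(benzyloxy)-5-hydroxy-7,8,6'-trimethoxyflavone | COc1cccc(OCc2ccccc2)c1-c1cc(=O)c2c(O)c(OCc3ccccc3)c(OC)c(OC)c2o1 | intermediate
17 | 6,2'-bis(benzyloxy)-5,7,8,6'-tetramethoxyflavone | COc1cccc(OCc2ccccc2)c1-c1cc(=O)c2c(OC)c(OCc3ccccc3)c(OC)c(OC)c2o1 | intermediate
18 | 6,2'-dihydroxy-5,7,8,6'-tetramethoxyflavone | COc1cccc(O)c1-c1cc(=O)c2c(OC)c(O)c(OC)c(OC)c2o1 | target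

**Step count and risks**

Total step count: 11. Longest linear sequence: 11 steps (1 to 18); compounds 3 and 8 are bought.

Steps most likely to fail:

Step 6. Part of the cyclobutenone may open with the hydroxyl turned inward, after which the ketene is captured by that hydroxyl (lactonisation) instead of closing onto the pyranone. The electron-rich hydroquinone may also oxidise in air during isolation. The fallback sets out from 10 and comes back at 14.
- The carbinol is silylated (TBSOTf, 2,6-lutidine, CH2Cl2) to the 4-silyloxycyclobutenone F1.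
- On heating in degassed toluene, F1 should pass through the silyloxy dienylketene F2 and the silyloxy cyclohexadienone F3 to the 5-O-silyl-8-hydroxyflavone F4. A wrongly rotated ketene can no longer lactonise and can only re-close and reopen, and no free hydroquinone is formed.
- Methylation of the free 8-hydroxyl (MeI, K2CO3, acetone) gives the 5-O-silyl-8-methyl ether F5.
- Desilylation with Bu4NF and AcOH in THF gives 14.

Step 4. Hydride abstraction from the hindered benzylic C2–H may be slow, so that oxidation at the benzyl ether methylene or loss of iodine competes. The fallback sets out from 6 and comes back at 7.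
- Soft enolisation (TBSOTf, Et3N, CH2Cl2) gives the 4-silyloxy-2H-pyran F6.
- Ph3CBF4 in CH2Cl2 removes the C2 hydride from this far more electron-rich diene (trityl-cation oxidation of a silyl enol ether) to give the 4-silyloxypyrylium tetrafluoroborate F7.
- Aqueous NaHCO3 work-up desilylates F7 to 7.

Step 8. The benzyl cation released at 70 °C may alkylate ring B (Friedel–Crafts C-benzylation), and the heating needed for complete debenzylation may begin to cleave the 8- or 6'-methyl ether. The fallback sets out from 14 and comes back at 15.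
- The benzyl ether is removed first by hydrogenolysis (H2, Pd/C, EtOAc–MeOH) to give 5,2'-dihydroxy-6,7,8,6'-tetramethoxyflavone F8.
- F8 is then subjected to the chelation-directed demethylation alone (AlCl3, MeCN, at the lowest temperature that cleaves the 6-methyl ether) to give 15.

**Further compounds**

F1 | step 6 | 4-{6-[2-(benzyloxy)-6-methoxyphenyl]-4-oxo-4H-pyran-3-yl}-4-[(tert-butyldimethylsilyl)oxy]-2,3-dimethoxycyclobut-2-en-1-one (racemic) | COC1=C(OC)C(O[Si](C)(C)C(C)(C)C)(c2coc(-c3c(OC)cccc3OCc3ccccc3)cc2=O)C1=O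
F2 | step 6 | (Z)-4-{6-[2-(benzyloxy)-6-methoxyphenyl]-4-oxo-4H-pyran-3-yl}-4-[(tert-butyldimethylsilyl)oxy]-2,3-dimethoxybuta-1,3-dien-1-one | COC(=C=O)/C(OC)=C(/O[Si](C)(C)C(C)(C)C)c1coc(-c2c(OC)cccc2OCc2ccccc2)cc1=O
F3 | step 6 | 2-[2-(benzyloxy)-6-methoxyphenyl]-5-[(tert-butyldimethylsilyl)oxy]-6,7-dimethoxy-8aH-chromene-4,8-dione (racemic) | COC1=C(OC)C(=O)C2OC(-c3c(OC)cccc3OCc3ccccc3)=CC(=O)C2=C1O[Si](C)(C)C(C)(C)C
F4 | step 6 | 2'-(benzyloxy)-5-[(tert-butyldimethylsilyl)oxy]-8-hydroxy-6,7,6'-trimethoxyflavone | COc1cccc(OCc2ccccc2)c1-c1cc(=O)c2c(O[Si](C)(C)C(C)(C)C)c(OC)c(OC)c(O)c2o1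
F5 | step 6 | 2'-(benzyloxy)-5-[(tert-butyldimethylsilyl)oxy]-6,7,8,6'-tetramethoxyflavone | COc1cccc(OCc2ccccc2)c1-c1cc(=O)c2c(O[Si](C)(C)C(C)(C)C)c(OC)c(OC)c(OC)c2o1
F6 | step 4 | 2-[2-(benzyloxy)-6-methoxyphenyl]-4-[(tert-butyldimethylsilyl)oxy]-5-iodo-2H-pyran (racemic) | CC(C)(C)[Si](C)(C)OC1=CC(c2c(OC)cccc2OCc2ccccc2)OC=C1I
F7 | step 4 | 2-[2-(benzyloxy)-6-methoxyphenyl]-4-[(tert-butyldimethylsilyl)oxy]-5-iodopyrylium tetrafluoroborate | CC(C)(C)[Si](C)(C)Oc1cc(-c2c(OC)cccc2OCc2ccccc2)[o+]cc1I.F[B-](F)(F)F
F8 | step 8 | 5,2'-dihydroxy-6,7,8,6'-tetramethoxyflavone | COc1cccc(O)c1-c1cc(=O)c2c(O)c(OC)c(OC)c(OC)c2o1
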